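The readings come from a simulation for an exercise, and the scatter is random.

Amounts first: the new flasks hold 0.060 M of free monomer, half of what maple held, at the same loading of 0.56 mol% of initiator.

the same everywhere: initiator 0.56 mol%

| charge | free monomer | temperature | remark | time |
|---|---|---|---|---|
| ash | 0.030 M | −15 °C | run made earlier |  |
| maple | 0.12 M | 20 °C | run made earlier |  |
| dawn | 0.060 M | 50 °C |  | 20 h |
| dusk | 0.060 M |  | at 50 °C until 10 h, from then on at −10 °C | 20 h |
| spring | 0.060 M | 20 °C |  | 20 h |
| autumn | 0.060 M | −10 °C |  | 20 h |

- ash (time / h: monomer in chains / %): 40.0: 0; 60.0: 0; 96.0: 1; 192: 1; 288: 1; 480: 0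
- maple (time / h: monomer in chains / %): 6.00: 0; 12.0: 2; 20.0: 2; 40.0: 8; 48.0: 10; 96.0: 25

(standard deviation of a reading: 1.5 percentage points)

- which flask leads in amount of monomer in chains, in percent of the free monomer charged ("all alike" within 1.5 percentage points) (dawn / dusk / spring / autumn / all alike)
- how much monomer in chains is there at the end, in percent of the free monomer charged: dawn
- how much monomer in chains is there at the end, in percent of the free monomer charged: dusk
- how much monomer in chains is there at the end, in percent of the free monomer charged: spring
- how much monomer in chains is there at the end, in percent of the free monomer charged: autumn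

Before any number, I ask which setting has to be known well. Living ends form from free monomer and initiator, and at fixed loading both go with the charge. Each living end then takes its share of the free monomer per hour, so the early percent in chains goes with the charge square 0.00360 M^2, the free monomer charged multiplied by itself. Living ends also pile up with time, so the early percent goes with time squared too. A charge or a time off by a factor 2 therefore moves the early percent by 4.00, and a loading off by the same factor moves it by 2. Those settings are given, so the weak number is the temperature step: ash reads 1 % at 288 h, against a scatter of 1.5 percentage points, and gives me nothing sharp.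

Spring needs no such step, since it shares maple's 20 °C. Maple reads 10 % at 48.0 h, and scaling that reading by charge square and time squared gives 0.434 % for spring, with the reading's scatter on it. Autumn runs 20 h, far shorter than ash's 288 h, so I expect nothing readable there. I put dawn first, and dusk below it, since dusk leaves dawn's temperature at 10 h, earlier than the end at 20 h; how far up they stand I can't tell from ash.

The forecast names dawn as leader, with 4 %, 1.5 %, 0.5 % and 0.03 % for dawn, dusk, spring and autumn, a spring figure above mine, and holds that "initiator exhaustion and the limited ramp cut this to about 4%".

The flasks give 20.2 % in dawn, 9.44 % in dusk, 0.407 % in spring and 0 % in autumn, so dawn leads.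

    free monomer + initiator → living end + monomer in chains (k = 0.180 M⁻¹ h⁻¹, Ea = 86.0 kJ mol⁻¹)
    free monomer + living end → monomer in chains + living end, rate k2*[living end]*[free monomer] (k = 1500 M⁻¹ h⁻¹, Ea = 59.0 kJ mol⁻¹)
    initiator → spent initiator (k = 0.410 h⁻¹, Ea = 95.0 kJ mol⁻¹)
    (constants at 50 °C)

Spring's 0.407 % stands against my 0.434 %, and the charge square now goes to dawn's neighbour. Dawn's 20.2 % is 0.226 as the negative logarithm of the free monomer fraction left, at charge square 0.00360 M^2. The neighbouring flask holds 0.10 M of free monomer at dawn's loading, temperature and time, so its charge square is 0.0100 M^2, or 2.78 times dawn's. Scaling the logarithm by that factor gives 46.6 % in chains. The neighbouring flask holds 45.4 % in chains, with 0.021 % of its initiator left.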